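You read these flasks at 4.0 h. Until then they stay closed and stirred at constant temperature, with nothing added: the rule I leave you was read from runs kept that way. Inside, starting complex trades leaving ligand for incoming ligand, giving complex with one exchanged and then complex with two exchanged.

common to all: starting complex 0.010 M
- eta: incoming ligand 0.37 equiv; leaving ligand 2 equiv; run made earlier
- alpha: incoming ligand 0.66 equiv; leaving ligand 2 equiv; run made earlier
- gamma: incoming ligand 0.79 equiv; leaving ligand 2 equiv; run made earlier
- midnight: incoming ligand 0.500 equiv; leaving ligand 2.00 equiv; time 4.0 h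
- spring: incoming ligand 0.800 equiv; leaving ligand 2.00 equiv; time 4.0 h
- autumn: incoming ligand 1.00 equiv; leaving ligand 2.00 equiv; time 4.0 h

| run | time / h | complex with one exchanged / % | complex with two exchanged / % |
|---|---|---|---|
| eta | 0.500 | 24.8 | 0.3 |
| eta | 1.00 | 22.9 | 0.5 |
| eta | 1.50 | 19.4 | 2.0 |
| eta | 2.50 | 12.4 | 0.6 |
| eta | 3.00 | 10.8 | 0 |
| alpha | 0.250 | 39.1 | 7.8 |
| alpha | 0.417 | 39.5 | 4.7 |
| alpha | 0.833 | 37.4 | 4.3 |
| alpha | 1.33 | 31.3 | 2.2 |
| alpha | 3.00 | 17.4 | 0 |
| gamma | 0.500 | 44.2 | 8.9 |
| gamma | 1.00 | 36.9 | 6.6 |
| gamma | 1.50 | 32.9 | 6.3 |
| gamma | 2.50 | 23.7 | 4.7 |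
| gamma | 3.00 | 20.5 | 2.5 |

(standard deviation of a reading: 1 percentage point)

- a reading or a percentage of complex with two exchanged counts all its forms, free or not

- how much complex with one exchanged is there at the end, in percent of the starting complex charged: for each flask in turn (midnight, spring, autumn)

You will come when the early exchange is behind us, so reckon with the slow fall it leaves. In the gamma run, complex with one exchanged goes from 44.2% at 0.500 h to 20.5% at 3.00 h. That reads as 0.307 h⁻¹, and I call it the fading rate: the pseudo-first-order constant of the slow fall of complex with one exchanged. Spring is charged almost like the gamma run, 0.800 equiv against 0.79 equiv, so I carry that last reading on to the end and expect 15.1% in spring.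

The forecast gives 9.8% for midnight, 15.3% for spring, which is above my figure, and 18% for autumn, and it calls the autumn figure “the least certain value”.

The flasks give 10.1%, 15.0% and 16.4%, in that order, so the forecast stands within the tolerance.

    complex with one exchanged + incoming ligand ⇌ leaving ligand + complex with two exchanged (K = 3.90, k = 0.660 M⁻¹ s⁻¹)
    leaving ligand + starting complex → side product B (k = 0.00260 M⁻¹ s⁻¹)
    starting complex + incoming ligand ⇌ leaving ligand + complex with one exchanged (K = 40.0, k = 0.590 M⁻¹ s⁻¹)
    complex with two exchanged + incoming ligand ⇌ idle adduct, settled at all times (K = 290 M⁻¹)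
    complex with one exchanged → side product A (k = 1.20 × 10⁻⁴ s⁻¹)

The largest single effect on the amount of complex with one exchanged in spring is its loss to side product A: without that step, spring holds 42.0% at the end instead of 15.0%. The fading rate, applied to the 27.9% of complex with one exchanged at 2.00 h in spring, gives 15.1% at the end. In autumn, from 30.2% at 2.00 h, it gives 16.3%, and the autumn flask holds 16.4%.

The earlier runs and the new flask are calculated with constants of no real substance; scatter was added.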